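**Retrosynthetic overview**
- The target comes from desilylation, Mitsunobu inversion at C8 with methacrylic acid, and an α-methylene-γ-lactone made by intramolecular epoxide opening with an O6-bound phosphonoacetate followed by HWE with formaldehyde.
- The C3 acetate and C15 alcohol come from an isoxazoline (masked β-hydroxy ketone) fused to ring A.
- Key step: an intramolecular nitrile oxide cycloaddition forms ring A (C3–C4) and the isoxazoline in one operation, closing the in,out-bridged 11-oxabicyclo[4.4.1]undecane on a preformed ring B.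
- Ring B with C5, C6 and C10 comes from an AlMe3 ring expansion of a 6,8-dioxabicyclo[3.2.1]octene ketal, itself made by ketalisation and desymmetrising RCM of (3R,4R)-hexa-1,5-diene-3,4-diol with 7-bromohept-1-en-4-one.
- Ring order: dioxolane → dihydropyran (bicyclic ketal) → oxepene (ring B) → ring A + isoxazoline → lactone.

Assumption: the SMILES is taken literally (all seven stereocentres R, which puts the ether oxygen on opposite ring faces at C5 and C10, an in,out-bridged bicycle); atom labels follow germacrane numbering (C3 CHOAc, C4/C15 CH–CH2OH, C5 ether CH, C6 lactone CH–O, C8 CH–O-methacrylate, C10 C–CH3, O5 ether oxygen, O6 lactone oxygen).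

**Route**

Step 1
Reactants: 1 4-bromobutanoyl chloride; 2 allyltrimethylsilane
Product: 3 7-bromohept-1-en-4-one
Conditions: AlCl3, CH2Cl2, −78 °C
Reagents that add atoms: none
Why: Hosomi–Sakurai-type Lewis-acid acylation of the allylsilane (SE2′) gives the β,γ-unsaturated ketone directly, the low temperature keeping the alkene out of conjugation; no stereocentre is formed.

Step 2
Reactants: 3 7-bromohept-1-en-4-one; 4 (3R,4R)-hexa-1,5-diene-3,4-diol
Product: 5 (4R,5R)-2-allyl-2-(3-bromopropyl)-4,5-divinyl-1,3-dioxolane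
Conditions: iPrOSiMe3 (2.2 equiv), TMSOTf (5 mol%), CH2Cl2, −20 °C
Reagents that add atoms: none
Why: Noyori-type silyl-mediated ketalisation forms the dioxolane without isomerising the β,γ-enone; the diol is C2-symmetric, so the ketal carbon is not yet a stereocentre and C5/C6 are carried over unchanged.

Step 3
Reactants: 5 (4R,5R)-2-allyl-2-(3-bromopropyl)-4,5-divinyl-1,3-dioxolane
Product: 6 (1R,5S,7R)-5-(3-bromopropyl)-7-vinyl-6,8-dioxabicyclo[3.2.1]oct-2-ene
Conditions: Grubbs II (2 mol%), CH2Cl2, 40 °C
Reagents that add atoms: none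
Why: Diastereotopic-group-selective ring-closing metathesis, in which only the vinyl group cis to the allyl arm can close the six-membered ring, so the ketal carbon C10 becomes a stereocentre fixed by C6 and the second vinyl group stays exo on C5.

Step 4
Reactants: 6 (1R,5S,7R)-5-(3-bromopropyl)-7-vinyl-6,8-dioxabicyclo[3.2.1]oct-2-ene
Product: 7 (2R,3R,7R)-7-(3-bromopropyl)-7-methyl-2-vinyl-2,3,6,7-tetrahydrooxepin-3-ol
Conditions: AlMe3 (4 equiv), CH2Cl2, −78 → 0 °C; aq. Rochelle salt
Reagents that add atoms: trimethylaluminium, C[Al](C)C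
Why: Proposed new method: alkylative ring expansion of the bicyclic ketal, in which AlMe3 binds the more accessible pyran oxygen O6, the C10–O6 bond ionises to a contact ion pair and the aluminate hands a methyl group to C10 on the face O6 has just left (retention), giving the oxepene with free C6–OH and the C10 methyl cis to the C5 vinyl and C6 hydroxyl (the arm therefore trans to C4, as the target requires); the closest known reactions are the DIBAL-H reductive ring expansion of 6,8-dioxabicyclo[3.2.1]octanes to cis-2,7-disubstituted oxepan-3-ols and the retentive cleavage of acetals by trialkylaluminium reagents.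

Step 5
Reactants: 7 (2R,3R,7R)-7-(3-bromopropyl)-7-methyl-2-vinyl-2,3,6,7-tetrahydrooxepin-3-ol
Product: 8 (2R,3R,7R)-7-methyl-7-(3-nitropropyl)-2-vinyl-2,3,6,7-tetrahydrooxepin-3-ol
Conditions: AgNO2, Et2O, 0 °C → rt, dark
Reagents that add atoms: silver nitrite, [Ag+].[O-]N=O
Why: Victor Meyer reaction (SN2 of the primary bromide by silver nitrite) gives the nitroalkane needed as nitrile oxide precursor; no stereocentre is touched.

Step 6
Reactants: 8 (2R,3R,7R)-7-methyl-7-(3-nitropropyl)-2-vinyl-2,3,6,7-tetrahydrooxepin-3-ol; 9 2-(diethoxyphosphoryl)acetic acid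
Product: 10 (2R,3R,7R)-7-methyl-7-(3-nitropropyl)-2-vinyl-2,3,6,7-tetrahydrooxepin-3-yl 2-(diethoxyphosphoryl)acetate
Conditions: DCC, DMAP (cat.), CH2Cl2, 0 °C → rt
Reagents that add atoms: none
Why: Steglich esterification of the allylic C6 alcohol; the phosphonoacetate protects O6 through the next steps and is the latent C11–C12 unit of the lactone.

Step 7
Reactants: 10 (2R,3R,7R)-7-methyl-7-(3-nitropropyl)-2-vinyl-2,3,6,7-tetrahydrooxepin-3-yl 2-(diethoxyphosphoryl)acetate
Product: 11 C7–C8 anti-epoxide of 10 (epoxide oxygen on the ring face opposite the C6 ester)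
Conditions: mCPBA, CH2Cl2, 0 °C
Reagents that add atoms: 3-chloroperbenzoic acid, OOC(=O)c1cccc(Cl)c1
Why: Prilezhaev epoxidation, selective for the cis-disubstituted ring alkene over the monosubstituted vinyl group and delivered to the face opposite the allylic acyloxy group (the C5 vinyl and C10 methyl shield that same face), which sets C7/C8 as the anti-epoxide and removes the ring alkene before the cycloaddition.

Step 8
Reactants: 11 C7–C8 anti-epoxide of 10
Product: 13 tetracyclic isoxazoline (ring A closed: C3=N–O–C15H2–C4 dihydroisoxazole fused to the in/out 11-oxabicyclo[4.4.1]undecane; C7–C8 epoxide; C6 O-phosphonoacetate), via nitrile oxide 12 (not isolated)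
Conditions: PhNCO (2.2 equiv), Et3N (cat.), toluene, 80 °C, syringe pump (2 mM)
Reagents that add atoms: none
Why: Mukaiyama dehydration of the nitroalkane and fused-mode intramolecular nitrile oxide–alkene cycloaddition form the C3–C4 and O–C15 bonds at once, closing the second oxepane between the trans-disposed arm and vinyl group (the strained in,out bicycle, reached irreversibly through a remote C–C bond) together with the isoxazoline; C4 is set by attack on the vinyl rotamer with H5 inside and C6 anti to the forming bond (minimal A1,3 strain), which places C15 trans to C6 on the new ring.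

Step 9
Reactants: 13 tetracyclic isoxazoline
Product: 15 β-hydroxy ketone (C3=O; C15–OH; C7–C8 epoxide; C6 O-phosphonoacetate), via hydroxy imine 14 (not isolated)
Conditions: Raney Ni, H2 (1 atm), B(OH)3, MeOH–H2O 5:1, rt
Reagents that add atoms: water, O
Why: Hydrogenolysis of the isoxazoline N–O bond and boric-acid-buffered hydrolysis of the β-hydroxy imine unmask the β-hydroxy ketone without epimerising C4 (no other reducible C=C is present at this stage).

Step 10
Reactants: 15 β-hydroxy ketone
Product: 16 15-O-TBS ether of 15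
Conditions: TBSCl, imidazole, DMF, 0 °C
Reagents that add atoms: tert-butyldimethylsilyl chloride, CC(C)(C)[Si](C)(C)Cl
Why: Silylation of the primary C15 alcohol so that only the later C3 hydroxyl is acetylated and only C8–OH is free in the Mitsunobu step.

Step 11
Reactants: 16 15-O-TBS ether of 15
Product: 17 C3 alcohol (3-OH cis to the C4 CH2OTBS group; C3 as in the target)
Conditions: L-Selectride, THF, −78 °C
Reagents that add atoms: none
Why: Ketone reduction with a bulky trialkylborohydride, which attacks C3 from the face opposite the adjacent CH2OTBS group (steric approach control as for 2-substituted cycloalkanones), giving the 3,4-cis alcohol.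

Step 12
Reactants: 17 C3 alcohol
Product: 18 C3 acetate of 17
Conditions: Ac2O, pyridine, DMAP (cat.), CH2Cl2, rt
Reagents that add atoms: acetic anhydride, CC(=O)OC(C)=O
Why: DMAP-catalysed acetylation of the only free hydroxyl; no stereocentre is affected.

Step 13
Reactants: 18 C3 acetate of 17
Product: 20 α-methylene-γ-lactone 8-epi-alcohol (15-O-TBS target lacking the methacryloyl group and epimeric at C8), via phosphono lactone 19 (not isolated)
Conditions: NaH (1.1 equiv), THF, 0 °C → rt; then (CH2O)n, rt
Reagents that add atoms: formaldehyde (from paraformaldehyde), C=O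
Why: Intramolecular epoxide alkylation followed by Horner–Wadsworth–Emmons olefination: the phosphonoacetate carbanion opens the anti-epoxide at C7 by 5-exo-tet attack with inversion (C11 enters cis to O6, giving the cis-fused lactone and leaving C8–OH on the opposite face), the alkoxide is quenched by the acidic α-phosphono C–H, and the resulting carbanion olefinates formaldehyde to give the exocyclic methylene.

Step 14
Reactants: 20 α-methylene-γ-lactone 8-epi-alcohol; 21 methacrylic acid
Product: 22 15-O-TBS ether of the target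
Conditions: PPh3, DIAD, toluene, 0 °C → rt
Reagents that add atoms: none
Why: Mitsunobu esterification inverts C8 (SN2 of the carboxylate on the alkoxyphosphonium), placing the methacrylate cis to the lactone as in the target.

Step 15
Reactants: 22 15-O-TBS ether of the target
Product: 23 target CNP0602302.1
Conditions: HF·pyridine, pyridine–THF, 0 °C → rt
Reagents that add atoms: none
Why: Buffered fluoride desilylation frees the C15 alcohol; the acetate, methacrylate and α-methylene lactone are inert to these conditions.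

**Compound list**

1 | 4-bromobutanoyl chloride | O=C(Cl)CCCBr | starting material
2 | allyltrimethylsilane | C=CC[Si](C)(C)C | starting material
3 | 7-bromohept-1-en-4-one | C=CCC(=O)CCCBr | intermediate
4 | (3R,4R)-hexa-1,5-diene-3,4-diol | C=C[C@@H](O)[C@H](O)C=C | starting material
5 | (4R,5R)-2-allyl-2-(3-bromopropyl)-4,5-divinyl-1,3-dioxolane | C=CCC1(CCCBr)O[C@H](C=C)[C@@H](C=C)O1 | intermediate
6 | (1R,5S,7R)-5-(3-bromopropyl)-7-vinyl-6,8-dioxabicyclo[3.2.1]oct-2-ene (7-exo-vinyl) | BrCCC[C@@]12CC=C[C@@H](O1)[C@@H](C=C)O2 | intermediate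
7 | (2R,3R,7R)-7-(3-bromopropyl)-7-methyl-2-vinyl-2,3,6,7-tetrahydrooxepin-3-ol (7-CH3 cis to 2-vinyl and 3-OH) | BrCCC[C@]1(C)CC=C[C@@H](O)[C@@H](C=C)O1 | intermediate
8 | (2R,3R,7R)-7-methyl-7-(3-nitropropyl)-2-vinyl-2,3,6,7-tetrahydrooxepin-3-ol | O=[N+]([O-])CCC[C@]1(C)CC=C[C@@H](O)[C@@H](C=C)O1 | intermediate
9 | 2-(diethoxyphosphoryl)acetic acid | OC(=O)CP(=O)(OCC)OCC | starting material
10 | (2R,3R,7R)-7-methyl-7-(3-nitropropyl)-2-vinyl-2,3,6,7-tetrahydrooxepin-3-yl 2-(diethoxyphosphoryl)acetate | O=[N+]([O-])CCC[C@]1(C)CC=C[C@@H](OC(=O)CP(=O)(OCC)OCC)[C@@H](C=C)O1 | intermediate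
11 | C7–C8 anti-epoxide of 10 (epoxide oxygen trans to the C6 ester) | O=[N+]([O-])CCC[C@]1(C)C[C@@H]2O[C@@H]2[C@@H](OC(=O)CP(=O)(OCC)OCC)[C@@H](C=C)O1 | intermediate
12 | nitrile oxide of 11 (C3≡N–O, not isolated) | [O-][N+]#CCC[C@]1(C)C[C@@H]2O[C@@H]2[C@@H](OC(=O)CP(=O)(OCC)OCC)[C@@H](C=C)O1 | intermediate
13 | tetracyclic isoxazoline (C3=N–O–C15H2–C4 dihydroisoxazole fused to ring A of the in,out 11-oxabicyclo[4.4.1]undecane; C7–C8 epoxide anti to O6; C6 O-phosphonoacetate; C4, C5, C6, C10 as in the target) | C[C@]12CCC3=NOC[C@H]3[C@@H](O1)[C@H](OC(=O)CP(=O)(OCC)OCC)[C@H]4O[C@H]4C2 | intermediate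
14 | β-hydroxy imine (C3=NH, C15–OH, not isolated) | C[C@]12CCC(=N)[C@@H](CO)[C@@H](O1)[C@H](OC(=O)CP(=O)(OCC)OCC)[C@H]3O[C@H]3C2 | intermediate
15 | β-hydroxy ketone (C3=O, C15–OH, C7–C8 epoxide, C6 O-phosphonoacetate) | C[C@]12CCC(=O)[C@@H](CO)[C@@H](O1)[C@H](OC(=O)CP(=O)(OCC)OCC)[C@H]3O[C@H]3C2 | intermediate
16 | 15-O-TBS ether of 15 | C[C@]12CCC(=O)[C@@H](CO[Si](C)(C)C(C)(C)C)[C@@H](O1)[C@H](OC(=O)CP(=O)(OCC)OCC)[C@H]3O[C@H]3C2 | intermediate
17 | C3 alcohol (3-OH cis to the C4 CH2OTBS group, C3 as in the target) | C[C@]12CC[C@@H](O)[C@@H](CO[Si](C)(C)C(C)(C)C)[C@@H](O1)[C@H](OC(=O)CP(=O)(OCC)OCC)[C@H]3O[C@H]3C2 | intermediate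
18 | C3 acetate of 17 | C[C@]12CC[C@@H](OC(C)=O)[C@@H](CO[Si](C)(C)C(C)(C)C)[C@@H](O1)[C@H](OC(=O)CP(=O)(OCC)OCC)[C@H]3O[C@H]3C2 | intermediate
19 | α-(diethoxyphosphoryl)-γ-lactone (C11–C7 bond cis to O6, C8–OH on the opposite face, C11 unassigned, not isolated) | O[C@H]1C[C@@]2(C)CC[C@@H](OC(C)=O)[C@@H](CO[Si](C)(C)C(C)(C)C)[C@@H](O2)[C@@H]2OC(=O)C(P(=O)(OCC)OCC)[C@@H]21 | intermediate
20 | α-methylene-γ-lactone 8-epi-alcohol (15-O-TBS target lacking the methacryloyl group, C8 epimeric) | O[C@H]1C[C@@]2(C)CC[C@@H](OC(C)=O)[C@@H](CO[Si](C)(C)C(C)(C)C)[C@@H](O2)[C@@H]2OC(=O)C(=C)[C@@H]21 | intermediate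
21 | methacrylic acid | C=C(C)C(=O)O | starting material
22 | 15-O-TBS ether of the target | C=C(C)C(=O)O[C@@H]1C[C@@]2(C)CC[C@@H](OC(C)=O)[C@@H](CO[Si](C)(C)C(C)(C)C)[C@@H](O2)[C@@H]2OC(=O)C(=C)[C@@H]21 | intermediate
23 | CNP0602302.1 | C=C(C)C(=O)O[C@@H]1C[C@@]2(C)CC[C@@H](OC(C)=O)[C@@H](CO)[C@@H](O2)[C@@H]2OC(=O)C(=C)[C@@H]21 | target

**Summary**

Total steps: 15. Longest linear sequence: 15 steps (1 → 23); compounds 4, 9 and 21 are bought.

Steps most likely to fail:

- **Step 4 (AlMe3 ring expansion).** The reagent may cleave the other C–O bond or fail to transfer methyl. The fallback exchanges the roles of the two carbon substituents and uses inversion instead of retention. It sets out from 4, which is ketalised with pent-4-en-2-one under the conditions of step 2 to the methyl ketal (4R,5R)-2-allyl-2-methyl-4,5-divinyl-1,3-dioxolane F1. Ring-closing metathesis turns this into (1R,5S,7R)-5-methyl-7-vinyl-6,8-dioxabicyclo[3.2.1]oct-2-ene F2. TiCl4 and (vinyloxy)trimethylsilane at −78 °C then open it by Mukaiyama-type attack on C10 from the face opposite the departing O6, giving the oxepenyl acetaldehyde F3 with the CH2CHO arm trans to the C5 vinyl group, as in 7. Henry condensation with nitromethane (NH4OAc) gives the (E)-nitroalkene F4, and NaBH4 reduction of its C=C bond comes back to the route at 8.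

- **Step 8 (cycloaddition closing the in,out ring).** The nitrile oxide may dimerise faster than it closes the strained ring. The fallback switches to a persistent dipole. It sets out from 11: TMSCl/Et3N gives the silyl nitronate, which is left to cyclise (intramolecular silyl nitronate–alkene cycloaddition, toluene, rt to 60 °C) to the N-(trimethylsilyloxy)isoxazolidine F5. TsOH then eliminates the silanol and comes back to the route at 13.

- **Step 14 (Mitsunobu inversion at the hindered C8 carbinol).** Elimination or retention is possible. The fallback inverts by an oxidation–reduction pair. It sets out from 20: Dess–Martin periodinane gives the C8 ketone F6, NaBH4/CeCl3 at −78 °C adds hydride anti to the C7 substituent to give the C8-inverted alcohol F7 (configured as in the target), and methacrylic anhydride/DMAP acylates it, coming back to the route at 22.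

**Further compounds**

F1 | step 4 | (4R,5R)-2-allyl-2-methyl-4,5-divinyl-1,3-dioxolane | C=CCC1(C)O[C@H](C=C)[C@@H](C=C)O1
F2 | step 4 | (1R,5S,7R)-5-methyl-7-vinyl-6,8-dioxabicyclo[3.2.1]oct-2-ene | C[C@@]12CC=C[C@@H](O1)[C@@H](C=C)O2
F3 | step 4 | 2-[(2R,3R)-3-hydroxy-7-methyl-2-vinyl-2,3,6,7-tetrahydrooxepin-7-yl]acetaldehyde (7-CH3 cis to 2-vinyl) | O=CC[C@]1(C)CC=C[C@@H](O)[C@@H](C=C)O1
F4 | step 4 | (2R,3R)-7-methyl-7-[(E)-3-nitroprop-2-enyl]-2-vinyl-2,3,6,7-tetrahydrooxepin-3-ol (7-CH3 cis to 2-vinyl) | O=[N+]([O-])/C=C/C[C@]1(C)CC=C[C@@H](O)[C@@H](C=C)O1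
F5 | step 8 | N-(trimethylsilyloxy)isoxazolidine analogue of 13 (C3 sp3, C3 unassigned) | C[C@]12CCC3N(O[Si](C)(C)C)OC[C@H]3[C@@H](O1)[C@H](OC(=O)CP(=O)(OCC)OCC)[C@H]4O[C@H]4C2
F6 | step 14 | C8 ketone derived from 20 | O=C1C[C@@]2(C)CC[C@@H](OC(C)=O)[C@@H](CO[Si](C)(C)C(C)(C)C)[C@@H](O2)[C@@H]2OC(=O)C(=C)[C@@H]21
F7 | step 14 | C8 epimer of 20 (8-OH configured as in the target) | O[C@@H]1C[C@@]2(C)CC[C@@H](OC(C)=O)[C@@H](CO[Si](C)(C)C(C)(C)C)[C@@H](O2)[C@@H]2OC(=O)C(=C)[C@@H]21
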